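**Retrosynthetic overview**
1. 7 ⇒ 6: only a K+/H+ exchange. The acid-labile free bis(hydrogen sulfate) is liberated last.
2. 6 ⇒ 2: the key disconnection is the C3–O bond. The flavonol 3-OH is added last by C3–H oxygenation of a flavone disulfate (oxirane on C2=C3, then isomerisation). This OH takes up sulfate first in a flavonol, so it is never present during sulfation.
3. 2 ⇒ 1: two O–S bonds at the two most acidic phenols (7, then 4') of luteolin.
4. Rings: rings A, C and B all come intact with luteolin. The only ring formed is the transient oxirane 4, which is opened in the same flask.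

Assumption: the target has no stereocentre or chiral axis, so no enantiomer control is needed, and the free bis(hydrogen sulfate) as drawn is taken as the final compound (salt 6 is its storage form).

**Step 1**
Reactants: 1 luteolin (5,7,3',4'-tetrahydroxyflavone)
Product: 2 bis(tetrabutylammonium) luteolin 7,4'-disulfate
Conditions: Bu4NHSO4 (2.3 equiv), DCC (10 equiv), pyridine, 4 °C to rt, 72 h; filter; Sephadex LH-20 (MeOH)
Reagents that add atoms: tetrabutylammonium hydrogen sulfate, CCCC[N+](CCCC)(CCCC)CCCC.OS(=O)(=O)[O-]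
Why: Carbodiimide-mediated O-sulfation, in which DCC activates hydrogen sulfate as an O-sulfonylisourea that passes SO3 to the unchelated, most acidic phenols in the order 7 then 4', while the chelated 5-OH and the 3'-OH next to the new anionic 4'-sulfate stay free; no stereocentre is formed.

**Step 2**
Reactants: 2 bis(tetrabutylammonium) luteolin 7,4'-disulfate
Product: 6 dipotassium quercetin 7,4'-disulfate, via bis-TMS ether 3 (not isolated), via oxirane 4 (not isolated), via silylated flavonol 5 (not isolated)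
Conditions: MSTFA (2.5 equiv), CH2Cl2, 40 °C, 1 h; DMDO (0.08 M in acetone, dried over 4 Å sieves, 3 equiv in portions), 0 °C, dark, 16 h; evaporate at 0 °C; pyridinium p-toluenesulfonate (5 mol %), CH2Cl2, 0 °C to rt; KOAc (6 equiv), AcOH (1 equiv), MeOH, 0 °C, Ar; filter the precipitate
Reagents that add atoms: dimethyldioxirane, CC1(C)OO1; potassium acetate, CC(=O)[O-].[K+]; N-methyl-N-(trimethylsilyl)trifluoroacetamide (MSTFA), CN(C(=O)C(F)(F)F)[Si](C)(C)C (its Me3Si groups stay only in 3, 4 and 5)
Why: Proposed new method: late-stage C3–H oxygenation of an ionic flavone bis(sulfate), in which the dioxirane transfers one oxygen atom through a concerted spiro transition state to the C2=C3 enol-ether π bond, the most nucleophilic site left because rings A and B carry only silyl ethers and electron-poor sulfate groups (sulfur already hexavalent, hence inert to the oxidant) and because the Bu4N+ ion pairs keep the dianion dissolved in neutral aprotic acetone/CH2Cl2, where sulfate monoesters do not hydrolyse; the weak acid then opens the C2–O bond of 4 with help from the O1 lone pair, and loss of H-3 gives the 3-hydroxy-4-pyranone 5, so the net change is C3–H to C3–OH and the two racemic stereocentres of 4 vanish; MeOH/KOAc strips the TMS groups and precipitates 6; the closest known reaction type is the dioxirane epoxidation–isomerisation of neutral, fully O-alkylated flavones to flavonols, which has not been shown on aryl sulfate salts or with transient silyl protection.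

**Step 3**
Reactants: 6 dipotassium quercetin 7,4'-disulfate
Product: 7 3',5-dihydroxy-4',7-bis(sulfooxy)flavonol (quercetin 7,4'-bis(hydrogen sulfate))
Conditions: sulfonated polystyrene cation-exchange resin (H+ form, excess), H2O, 0–4 °C, 10 min; filter; freeze-dry at once, store at −20 °C
Reagents that add atoms: none
Why: Simple cation exchange (acid–base metathesis), which is safe because acid hydrolysis of aryl sulfate monoesters in dilute water near 0 °C is far slower than the exchange; no stereocentre is involved.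

**Compound list**
1 | luteolin (5,7,3',4'-tetrahydroxyflavone) | O=c1cc(-c2ccc(O)c(O)c2)oc2cc(O)cc(O)c12 | starting material
2 | bis(tetrabutylammonium) luteolin 7,4'-disulfate (5-OH and 3'-OH free) | O=c1cc(-c2ccc(OS(=O)(=O)[O-])c(O)c2)oc2cc(OS(=O)(=O)[O-])cc(O)c12.CCCC[N+](CCCC)(CCCC)CCCC.CCCC[N+](CCCC)(CCCC)CCCC | intermediate
3 | 5,3'-bis-O-trimethylsilyl ether of 2 | O=c1cc(-c2ccc(OS(=O)(=O)[O-])c(O[Si](C)(C)C)c2)oc2cc(OS(=O)(=O)[O-])cc(O[Si](C)(C)C)c12.CCCC[N+](CCCC)(CCCC)CCCC.CCCC[N+](CCCC)(CCCC)CCCC | intermediate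
4 | 2,3-oxirane of 3 (cis-fused 2,3-epoxyflavanone, racemic, one enantiomer drawn) | O=C1[C@H]2O[C@@]2(c3ccc(OS(=O)(=O)[O-])c(O[Si](C)(C)C)c3)Oc3cc(OS(=O)(=O)[O-])cc(O[Si](C)(C)C)c31.CCCC[N+](CCCC)(CCCC)CCCC.CCCC[N+](CCCC)(CCCC)CCCC | intermediate
5 | bis(tetrabutylammonium) 5,3'-bis-O-trimethylsilylquercetin 7,4'-disulfate (3-OH free) | O=c1c(O)c(-c2ccc(OS(=O)(=O)[O-])c(O[Si](C)(C)C)c2)oc2cc(OS(=O)(=O)[O-])cc(O[Si](C)(C)C)c12.CCCC[N+](CCCC)(CCCC)CCCC.CCCC[N+](CCCC)(CCCC)CCCC | intermediate
6 | dipotassium quercetin 7,4'-disulfate | O=c1c(O)c(-c2ccc(OS(=O)(=O)[O-])c(O)c2)oc2cc(OS(=O)(=O)[O-])cc(O)c12.[K+].[K+] | intermediate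
7 | 3',5-dihydroxy-4',7-bis(sulfooxy)flavonol (achiral) | O=c1c(O)c(-c2ccc(OS(=O)(=O)O)c(O)c2)oc2cc(OS(=O)(=O)O)cc(O)c12 | target

Total step count: 3. Longest linear sequence: 3.

**Steps most likely to fail**

First, step 2 (the new C3–H oxygenation).
- **Risks:** the push-pull C2=C3 bond may epoxidise slowly. Excess dioxirane may over-oxidise 5. The TMS groups may be lost early, followed by phenol oxidation.
- **Fallback:** it uses known chemistry on neutral protected sulfate diesters, sets out from 1 and comes back at 6.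
- Compound 1 is treated with 2,2,2-trichloroethyl chlorosulfate (2.1 equiv), Et3N and 4-(dimethylamino)pyridine in THF at 0 °C. Silica chromatography then gives luteolin 7,4'-bis(2,2,2-trichloroethyl sulfate) F1.
- Ac2O/pyridine gives 5,3'-di-O-acetylluteolin 7,4'-bis(2,2,2-trichloroethyl sulfate) F2.
- Dimethyldioxirane in acetone/CH2Cl2 gives the racemic 2,3-oxirane of the diacetate F3.
- Catalytic p-toluenesulfonic acid isomerises this oxirane to 5,3'-di-O-acetylquercetin 7,4'-bis(2,2,2-trichloroethyl sulfate) F4. This is the established flavone-to-flavonol sequence on a neutral, fully O-protected flavone.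
- Zn dust/HCO2NH4 in MeOH removes both trichloroethyl groups by reductive fragmentation. The product is bis(ammonium) 5,3'-di-O-acetylquercetin 7,4'-disulfate F5.
- K2CO3 in MeOH cleaves the acetates and supplies potassium, giving 6.

Second, step 1 (reagent-controlled 7,4'-disulfation).
- **Risks:** the reaction may stop at the 7-monosulfate, or some 3'-sulfate may form that is hard to separate as a salt.
- **Fallback:** the regiochemistry is fixed by protecting groups. The fallback sets out from 1 and comes back at 2.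
- BnBr (2.1 equiv)/K2CO3 in DMF alkylates the two most acidic phenols to give 7,4'-di-O-benzylluteolin F6.
- TIPSCl/imidazole silylates the only unchelated phenol left, giving 7,4'-di-O-benzyl-3'-O-triisopropylsilylluteolin F7.
- H2 over Pd/C in EtOAc gives 3'-O-triisopropylsilylluteolin F8.
- Excess Bu4NHSO4/DCC in pyridine can now only give bis(tetrabutylammonium) 3'-O-triisopropylsilylluteolin 7,4'-disulfate F9.
- Bu4NF buffered with AcOH in THF at 0 °C then gives 2.

Third, step 3 (liberation of the free acid).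
- **Risks:** desulfation may occur on the strongly acidic resin, or autocatalytically while the solution is concentrated.
- **Fallback:** precipitation metathesis replaces ion exchange. The fallback sets out from 6 and comes back at 7.
- Ba(OAc)2 in water followed by cold EtOH precipitates barium quercetin 7,4'-disulfate F10.
- Exactly one equivalent of cold dilute H2SO4 then precipitates BaSO4. This leaves a solution of 7 that has never seen excess acid, and it is freeze-dried or used directly.

**Further compounds**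
F1 | step 2 | luteolin 7,4'-bis(2,2,2-trichloroethyl sulfate) | O=c1cc(-c2ccc(OS(=O)(=O)OCC(Cl)(Cl)Cl)c(O)c2)oc2cc(OS(=O)(=O)OCC(Cl)(Cl)Cl)cc(O)c12
F2 | step 2 | 5,3'-di-O-acetylluteolin 7,4'-bis(2,2,2-trichloroethyl sulfate) | O=c1cc(-c2ccc(OS(=O)(=O)OCC(Cl)(Cl)Cl)c(OC(C)=O)c2)oc2cc(OS(=O)(=O)OCC(Cl)(Cl)Cl)cc(OC(C)=O)c12
F3 | step 2 | 2,3-oxirane of F2 (cis-fused, racemic, one enantiomer drawn) | O=C1[C@H]2O[C@@]2(c3ccc(OS(=O)(=O)OCC(Cl)(Cl)Cl)c(OC(C)=O)c3)Oc3cc(OS(=O)(=O)OCC(Cl)(Cl)Cl)cc(OC(C)=O)c31
F4 | step 2 | 5,3'-di-O-acetylquercetin 7,4'-bis(2,2,2-trichloroethyl sulfate) | O=c1c(O)c(-c2ccc(OS(=O)(=O)OCC(Cl)(Cl)Cl)c(OC(C)=O)c2)oc2cc(OS(=O)(=O)OCC(Cl)(Cl)Cl)cc(OC(C)=O)c12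
F5 | step 2 | bis(ammonium) 5,3'-di-O-acetylquercetin 7,4'-disulfate | O=c1c(O)c(-c2ccc(OS(=O)(=O)[O-])c(OC(C)=O)c2)oc2cc(OS(=O)(=O)[O-])cc(OC(C)=O)c12.[NH4+].[NH4+]
F6 | step 1 | 7,4'-di-O-benzylluteolin | O=c1cc(-c2ccc(OCc3ccccc3)c(O)c2)oc2cc(OCc3ccccc3)cc(O)c12
F7 | step 1 | 7,4'-di-O-benzyl-3'-O-triisopropylsilylluteolin | O=c1cc(-c2ccc(OCc3ccccc3)c(O[Si](C(C)C)(C(C)C)C(C)C)c2)oc2cc(OCc3ccccc3)cc(O)c12
F8 | step 1 | 3'-O-triisopropylsilylluteolin | O=c1cc(-c2ccc(O)c(O[Si](C(C)C)(C(C)C)C(C)C)c2)oc2cc(O)cc(O)c12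
F9 | step 1 | bis(tetrabutylammonium) 3'-O-triisopropylsilylluteolin 7,4'-disulfate | O=c1cc(-c2ccc(OS(=O)(=O)[O-])c(O[Si](C(C)C)(C(C)C)C(C)C)c2)oc2cc(OS(=O)(=O)[O-])cc(O)c12.CCCC[N+](CCCC)(CCCC)CCCC.CCCC[N+](CCCC)(CCCC)CCCC
F10 | step 3 | barium quercetin 7,4'-disulfate | O=c1c(O)c(-c2ccc(OS(=O)(=O)[O-])c(O)c2)oc2cc(OS(=O)(=O)[O-])cc(O)c12.[Ba+2]
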